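**Plan**

1. Retrosynthetic cuts: (i) C12–C13 (aldol) and the lactone O–C16 bond, which separate a bicyclic C12 aldehyde from a four-carbon hydroxy ester made from dimethyl (S)-malate; (ii) C4–C18 and the C3 oxidation level; (iii) C1–C2 and C3–C4 of ring A together; (iv) the cyclobutane bond of (1S,5S)-verbenone.
2. Forward order: ring B is the six-membered ring of verbenone (vinyl cuprate addition, C9 alkylation, cyclobutane C–C cleavage give a vinyl/2-propenyl 1,5-diene). Ring A is then closed in one ene–yne–ene metathesis cascade with a two-carbon ethynylboron unit. The C13–C16 chain is joined last and the lactone closes on deprotection.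
3. Enabling feature: C1 and C4 of ring A hang on the neighbouring ring-B atoms C10 and C5, and O3 and O19 stand 1,3 across C4. One boron atom can therefore bridge C3 and O19 in a five-membered oxaborole and later be exchanged for the C3 oxygen.
4. Stereochemistry: C5 from verbenone; C10 by cuprate addition anti to the CMe2 bridge; C9 by equilibration; C4 by enolate methylation anti to the C10 methyl; C3 by axial hydride delivery; C14 from (S)-malate; C13 and C12 by a chelated dianion aldol.

Key step: step 8

Remark: labdane numbering (C1–C20) is used for all intermediates, and commercial (1S,5S)-(−)-verbenone is assumed to be brought to high enantiomeric purity before use.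

**Route**

Step 1
Reactants: 1 (1S,5S)-(−)-verbenone
Product: 2 4,6,6-trimethyl-4-vinylbicyclo[3.1.1]heptan-2-one (vinyl anti to the CMe2 bridge)
Conditions: CH2=CHMgBr, CuBr·SMe2 (10 mol %), THF, −40 to 0 °C; aq NH4Cl
Reagents that add atoms: vinylmagnesium bromide C=C[Mg]Br
Why: Copper-catalysed conjugate addition of the vinyl Grignard reagent to the β-methyl enone creates the quaternary carbon C10, the nucleophile entering anti to the CMe2 bridge so that the vinyl group (future C1 arm) ends trans to the bridge carbon that later becomes the C4 arm on C5.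

Step 2
Reactants: 2 4,6,6-trimethyl-4-vinylbicyclo[3.1.1]heptan-2-one
Product: 3 methyl 2-(4,6,6-trimethyl-2-oxo-4-vinylbicyclo[3.1.1]heptan-3-yl)acetate (acetate arm cis to vinyl)
Conditions: LiN(iPr)2, THF, −78 °C; BrCH2CO2Me, DMPU, −78 to −20 °C
Reagents that add atoms: methyl bromoacetate COC(=O)CBr
Why: Kinetic enolate alkylation: the bridgehead α-carbon (C7) cannot enolise (Bredt's rule), so only the C8–C9 enolate forms and is alkylated anti to the CMe2 bridge; this C9 configuration is the wrong one and is corrected by equilibration in step 4.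

Step 3
Reactants: 3 methyl 2-(4,6,6-trimethyl-2-oxo-4-vinylbicyclo[3.1.1]heptan-3-yl)acetate
Product: 4 methyl 2-[2-acetoxy-6-methyl-5-(prop-1-en-2-yl)-6-vinylcyclohex-2-en-1-yl]acetate (C9 arm cis to vinyl)
Conditions: BF3·OEt2, Zn(OAc)2, Ac2O, 0 °C to rt
Reagents that add atoms: acetic anhydride CC(=O)OC(C)=O
Why: Lewis-acid-promoted acylative cyclobutane fragmentation (retro-Prins-type C–C cleavage): O-acylation of the ketone breaks the strained bond between the α-bridgehead and the CMe2 carbon to give the C7=C8 enol acetate and a tertiary cation that loses a proton to the 2-propenyl group, leaving C5, C9 and C10 untouched.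

Step 4
Reactants: 4 methyl 2-[2-acetoxy-6-methyl-5-(prop-1-en-2-yl)-6-vinylcyclohex-2-en-1-yl]acetate
Product: 6 methyl 2-[2-methyl-6-oxo-3-(prop-1-en-2-yl)-2-vinylcyclohexyl]acetate (C9 arm trans to vinyl), via C9-epimeric ketone 5 (not isolated)
Conditions: K2CO3, MeOH, rt
Reagents that add atoms: none
Why: Methanolysis of the enol acetate (transesterification) liberates the C8 ketone, and the carbonate base epimerises C9 through the enolate to the thermodynamic all-equatorial isomer, in which the acetate arm is trans to vinyl and cis to the C10 methyl as in the target.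

Step 5
Reactants: 6 methyl 2-[2-methyl-6-oxo-3-(prop-1-en-2-yl)-2-vinylcyclohexyl]acetate
Product: 7 methyl 2-[3-(3-hydroxyprop-1-en-2-yl)-2-methyl-6-oxo-2-vinylcyclohexyl]acetate
Conditions: SeO2 (0.3 equiv), t-BuOOH, CH2Cl2, rt
Reagents that add atoms: selenium dioxide O=[Se]=O; tert-butyl hydroperoxide CC(C)(C)OO (terminal oxidant)
Why: Riley allylic oxidation (ene reaction, then [2,3]-sigmatropic shift) hydroxylates the methyl group of the electron-rich 1,1-disubstituted 2-propenyl unit (future C19), whereas the vinyl group has no allylic hydrogen and the ketone α-positions should not react at room temperature.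

Step 6
Reactants: 7 methyl 2-[3-(3-hydroxyprop-1-en-2-yl)-2-methyl-6-oxo-2-vinylcyclohexyl]acetate
Product: 8 methyl 2-[3-(3-hydroxyprop-1-en-2-yl)-2-methyl-6-methylidene-2-vinylcyclohexyl]acetate
Conditions: Ph3PCH3Br, KOtBu, THF, 0 °C to rt
Reagents that add atoms: methyltriphenylphosphonium bromide C[P+](c1ccccc1)(c1ccccc1)c1ccccc1.[Br-]
Why: Wittig methylenation of the C8 ketone with excess ylide (the alcohol rides through as its alkoxide and the methyl ester is far less electrophilic); C9 stays in its thermodynamic configuration and is now locked.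

Step 7
Reactants: 9 ethynylmagnesium bromide; 10 triisopropyl borate
Product: 11 diisopropyl ethynylboronate
Conditions: THF, −78 °C; HCl in Et2O, −78 °C to rt; filtration; used as a titrated solution
Reagents that add atoms: none
Why: Addition of the alkynyl Grignard reagent to the trialkyl borate gives the tetracoordinate borate, which anhydrous HCl collapses to the alkynylboronic ester, the standard preparation of 1-alkynyl diisopropyl boronates.

Step 8
Reactants: 8 methyl 2-[3-(3-hydroxyprop-1-en-2-yl)-2-methyl-6-methylidene-2-vinylcyclohexyl]acetate; 11 diisopropyl ethynylboronate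
Product: 14 methyl 19-hydroxy-3-oxo-13,14,15,16,18-pentanorlabda-1,8(17)-dien-12-oate (C4 epimers), via mixed boronic ester 12 (not isolated), via cyclic dienylboronic ester 13 (not isolated)
Conditions: 11 (1.2 equiv), CH2Cl2, rt, then vacuum; RuCl2(=CHPh)(H2IMes)(PCy3) (second-generation Grubbs catalyst, 10 mol %), toluene (5 mM), 80 °C; then 30% H2O2, NaH2PO4/Na2HPO4 buffer (pH 7), THF, 0 °C
Reagents that add atoms: hydrogen peroxide OO
Why: Proposed new method: transesterification ties the ethynylboron unit to O19; the ruthenium methylidene then adds to the unsubstituted alkyne terminus (C2) to give the α-boryl vinylcarbene at C3, which closes the five-membered oxaborole onto the 1,1-disubstituted alkene at C4 (exo-mode ring-closing enyne metathesis, C3=C4), and the C2 vinyl group so formed undergoes ring-closing diene metathesis with the C10 vinyl group to close six-membered ring A (C1=C2) with loss of ethene. The closest known reactions are the boron-tethered ring-closing enyne metathesis of alkynylboronic esters with allylic alcohols and ene–yne–ene (dienyne) metathesis cascades; new here is their merger, so that a carbocycle is built across the tether and both closures, one of them to a tetrasubstituted alkene, occur in one pot. No stereocentre is created: C5, C9 and C10 are spectators, and C4 and C3 are set later from the planar product. The selectivity needed is regiochemical (carbene on C3, not C2) and chemoselective (the C8 methylidene must stay out); the first is secured by the usual preference of ruthenium alkylidenes for the unsubstituted alkyne terminus together with the short B–O tether that allows only the five-membered closure, the second because any closure through C17 would give a bridgehead alkene or a cyclobutene. Buffered H2O2 then converts the C3–B bond into the C3 carbonyl and frees O19, so the boron helper leaves as boric acid.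

Step 9
Reactants: 14 methyl 19-hydroxy-3-oxo-13,14,15,16,18-pentanorlabda-1,8(17)-dien-12-oate
Product: 15 methyl 19-(tert-butyldimethylsilyloxy)-3-oxo-13,14,15,16,18-pentanorlabda-1,8(17)-dien-12-oate (C4 epimers)
Conditions: TBSCl, imidazole, CH2Cl2, 0 °C
Reagents that add atoms: tert-butyldimethylsilyl chloride CC(C)(C)[Si](C)(C)Cl
Why: Standard silylation of the primary alcohol masks O19 before the enolate chemistry.

Step 10
Reactants: 15 methyl 19-(tert-butyldimethylsilyloxy)-3-oxo-13,14,15,16,18-pentanorlabda-1,8(17)-dien-12-oate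
Product: 16 methyl 19-(tert-butyldimethylsilyloxy)-3-oxo-13,14,15,16-tetranorlabda-1,8(17)-dien-12-oate (C18 methyl equatorial and C19 axial)
Conditions: LiN(iPr)2 (1.05 equiv), THF, −78 °C; MeI, DMPU, −78 to −30 °C
Reagents that add atoms: iodomethane CI
Why: Enolate alkylation: only C4 can be deprotonated (C2 is vinylic and the γ-carbon C10 is quaternary), and the cross-conjugated lithium dienolate should be methylated at C4 on the face opposite the axial C10 methyl (1,3-diaxial hindrance), which places C18 equatorial and the C19 arm axial, the same facial preference as in the classical methylation of 3-oxo-4-carboxylates of 10-methyldecalins.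

Step 11
Reactants: 16 methyl 19-(tert-butyldimethylsilyloxy)-3-oxo-13,14,15,16-tetranorlabda-1,8(17)-dien-12-oate
Product: 17 methyl 19-(tert-butyldimethylsilyloxy)-3-oxo-13,14,15,16-tetranorlabd-8(17)-en-12-oate
Conditions: [(Ph3P)CuH]6, wet toluene, rt
Reagents that add atoms: none
Why: Conjugate reduction with the copper hydride is chemoselective for the enone and should leave the isolated 1,1-disubstituted alkene, the ester and the silyl ether untouched; no stereocentre is formed.

Step 12
Reactants: 17 methyl 19-(tert-butyldimethylsilyloxy)-3-oxo-13,14,15,16-tetranorlabd-8(17)-en-12-oate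
Product: 18 methyl 19-(tert-butyldimethylsilyloxy)-3α-hydroxy-13,14,15,16-tetranorlabd-8(17)-en-12-oate (C3 hydroxyl equatorial and cis to C19)
Conditions: NaBH4, MeOH–THF, 0 °C
Reagents that add atoms: none
Why: Borohydride reduction of the hindered 4,4-disubstituted 3-ketone should occur by axial hydride attack (the equatorial trajectory is blocked by the axial C19 arm) and give the equatorial C3 alcohol, as with 4,4-dimethyl-3-oxo terpenoids.

Step 13
Reactants: 18 methyl 19-(tert-butyldimethylsilyloxy)-3α-hydroxy-13,14,15,16-tetranorlabd-8(17)-en-12-oate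
Product: 19 methyl 3α,19-bis(tert-butyldimethylsilyloxy)-13,14,15,16-tetranorlabd-8(17)-en-12-oate
Conditions: TBSOTf, 2,6-lutidine, CH2Cl2, 0 °C
Reagents that add atoms: tert-butyldimethylsilyl trifluoromethanesulfonate CC(C)(C)[Si](C)(C)OS(=O)(=O)C(F)(F)F
Why: Silyl triflate/lutidine silylation of the hindered secondary alcohol removes the last acidic proton before the aldol step.

Step 14
Reactants: 19 methyl 3α,19-bis(tert-butyldimethylsilyloxy)-13,14,15,16-tetranorlabd-8(17)-en-12-oate
Product: 20 3α,19-bis(tert-butyldimethylsilyloxy)-13,14,15,16-tetranorlabd-8(17)-en-12-al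
Conditions: iBu2AlH (1.1 equiv), CH2Cl2, −78 °C; MeOH, aq potassium sodium tartrate
Reagents that add atoms: none
Why: Low-temperature half-reduction of the methyl ester with iBu2AlH stops at the tetrahedral aluminium hemiacetal, which gives the C12 aldehyde on work-up.

Step 15
Reactants: 21 dimethyl (S)-malate
Product: 22 methyl (S)-3,4-dihydroxybutanoate
Conditions: BH3·SMe2, NaBH4 (5 mol %), THF, rt; MeOH
Reagents that add atoms: none
Why: Hydroxyl-directed (chelation-controlled) borane reduction reduces only the ester next to the free hydroxyl, and the stereocentre (future C14) is not touched.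

Step 16
Reactants: 22 methyl (S)-3,4-dihydroxybutanoate
Product: 23 methyl (S)-4-(tert-butyldimethylsilyloxy)-3-hydroxybutanoate
Conditions: TBSCl (1.05 equiv), imidazole, CH2Cl2, −20 °C
Reagents that add atoms: tert-butyldimethylsilyl chloride CC(C)(C)[Si](C)(C)Cl
Why: Selective silylation of the primary hydroxyl of the 1,2-diol at low temperature.

Step 17
Reactants: 20 3α,19-bis(tert-butyldimethylsilyloxy)-13,14,15,16-tetranorlabd-8(17)-en-12-al; 23 methyl (S)-4-(tert-butyldimethylsilyloxy)-3-hydroxybutanoate
Product: 24 methyl (12R,13R,14S)-3α,15,19-tris(tert-butyldimethylsilyloxy)-12,14-dihydroxylabd-8(17)-en-16-oate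
Conditions: 23 (1.5 equiv), LiN(iPr)2 (2.2 equiv per 23), THF, −78 to −40 °C; then 20, −78 °C; aq NH4Cl
Reagents that add atoms: none
Why: Fráter–Seebach-type aldol addition: the lithium-chelated Z(O)-enolate/alkoxide dianion should be attacked by the aldehyde anti to the CH2OSi substituent on C14 (C13 anti to O14 in the open chain, which is cis on the future lactone), and through a Zimmerman–Traxler chair the Z-enolate should give the syn C12/C13 relationship of the target.

Step 18
Reactants: 24 methyl (12R,13R,14S)-3α,15,19-tris(tert-butyldimethylsilyloxy)-12,14-dihydroxylabd-8(17)-en-16-oate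
Product: 26 (12R,13R,14S)-3α,12,14,19-tetrahydroxy-5β,9βH,10α-labd-8(17)-en-16,15-olide (CNP0113086.1), via pentahydroxy methyl ester 25 (not isolated)
Conditions: HF·pyridine, pyridine–THF, 0 °C to rt
Reagents that add atoms: none
Why: Fluoride-mediated global desilylation frees O3, O19 and O15, and the C15 hydroxyl then lactonises onto the C16 methyl ester (five-membered ring) without touching any stereocentre.

**Compound list**

1 | (1S,5S)-(−)-verbenone, (1S,5S)-4,6,6-trimethylbicyclo[3.1.1]hept-3-en-2-one | O=C1C=C(C)[C@@H]2C[C@H]1C2(C)C | starting material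
2 | 4,6,6-trimethyl-4-vinylbicyclo[3.1.1]heptan-2-one, vinyl anti to the CMe2 bridge, bridgeheads as in 1 | O=C1C[C@](C)(C=C)[C@@H]2C[C@H]1C2(C)C | intermediate
3 | methyl 2-(4,6,6-trimethyl-2-oxo-4-vinylbicyclo[3.1.1]heptan-3-yl)acetate, acetate arm anti to the CMe2 bridge and cis to vinyl | O=C1[C@H](CC(=O)OC)[C@](C)(C=C)[C@@H]2C[C@H]1C2(C)C | intermediate
4 | methyl 2-[2-acetoxy-6-methyl-5-(prop-1-en-2-yl)-6-vinylcyclohex-2-en-1-yl]acetate; C7=C8 enol acetate, C9 arm cis to vinyl, C10 methyl cis to the C5 propenyl group | CC(=O)OC1=CC[C@H](C(C)=C)[C@@](C)(C=C)[C@H]1CC(=O)OC | intermediate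
5 | methyl 2-[2-methyl-6-oxo-3-(prop-1-en-2-yl)-2-vinylcyclohexyl]acetate, C9 epimer with the acetate arm cis to vinyl | O=C1CC[C@H](C(C)=C)[C@@](C)(C=C)[C@H]1CC(=O)OC | intermediate
6 | methyl 2-[2-methyl-6-oxo-3-(prop-1-en-2-yl)-2-vinylcyclohexyl]acetate, acetate arm and propenyl group both cis to the C10 methyl and trans to vinyl | O=C1CC[C@H](C(C)=C)[C@@](C)(C=C)[C@@H]1CC(=O)OC | intermediate
7 | methyl 2-[3-(3-hydroxyprop-1-en-2-yl)-2-methyl-6-oxo-2-vinylcyclohexyl]acetate, configuration as 6 | O=C1CC[C@H](C(=C)CO)[C@@](C)(C=C)[C@@H]1CC(=O)OC | intermediate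
8 | methyl 2-[3-(3-hydroxyprop-1-en-2-yl)-2-methyl-6-methylidene-2-vinylcyclohexyl]acetate, configuration as 6 | C=C1CC[C@H](C(=C)CO)[C@@](C)(C=C)[C@@H]1CC(=O)OC | intermediate
9 | ethynylmagnesium bromide | C#C[Mg]Br | starting material
10 | triisopropyl borate | CC(C)OB(OC(C)C)OC(C)C | starting material
11 | diisopropyl ethynylboronate | C#CB(OC(C)C)OC(C)C | intermediate
12 | mixed isopropyl boronic ester of 8 at O19 carrying the ethynyl group on boron | C=C1CC[C@H](C(=C)COB(OC(C)C)C#C)[C@@](C)(C=C)[C@@H]1CC(=O)OC | intermediate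
13 | tricyclic dienylboronic ester: ring A 1,3-diene (C1=C2, C3=C4) with a C3–B(OiPr)–O19–C19 oxaborole fused at C3=C4 | C=C1CC[C@@H]2C3=C(C=C[C@@]2(C)[C@@H]1CC(=O)OC)B(OC(C)C)OC3 | intermediate
14 | methyl 19-hydroxy-3-oxo-13,14,15,16,18-pentanorlabda-1,8(17)-dien-12-oate, C4 epimers; C5, C9, C10 as in andrographolide (5β-H, 9β-H, 10α-CH3) | C=C1CC[C@@H]2C(CO)C(=O)C=C[C@@]2(C)[C@@H]1CC(=O)OC | intermediate
15 | 19-O-tert-butyldimethylsilyl ether of 14, C4 epimers | C=C1CC[C@@H]2C(CO[Si](C)(C)C(C)(C)C)C(=O)C=C[C@@]2(C)[C@@H]1CC(=O)OC | intermediate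
16 | methyl 19-(tert-butyldimethylsilyloxy)-3-oxo-13,14,15,16-tetranorlabda-1,8(17)-dien-12-oate, C18 methyl equatorial, C19 axial and cis to C20 | C=C1CC[C@@H]2[C@](C)(CO[Si](C)(C)C(C)(C)C)C(=O)C=C[C@@]2(C)[C@@H]1CC(=O)OC | intermediate
17 | methyl 19-(tert-butyldimethylsilyloxy)-3-oxo-13,14,15,16-tetranorlabd-8(17)-en-12-oate | C=C1CC[C@@H]2[C@](C)(CO[Si](C)(C)C(C)(C)C)C(=O)CC[C@@]2(C)[C@@H]1CC(=O)OC | intermediate
18 | methyl 19-(tert-butyldimethylsilyloxy)-3α-hydroxy-13,14,15,16-tetranorlabd-8(17)-en-12-oate, equatorial C3 hydroxyl cis to C19 | C=C1CC[C@@H]2[C@](C)(CO[Si](C)(C)C(C)(C)C)[C@H](O)CC[C@@]2(C)[C@@H]1CC(=O)OC | intermediate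
19 | methyl 3α,19-bis(tert-butyldimethylsilyloxy)-13,14,15,16-tetranorlabd-8(17)-en-12-oate | C=C1CC[C@@H]2[C@](C)(CO[Si](C)(C)C(C)(C)C)[C@H](O[Si](C)(C)C(C)(C)C)CC[C@@]2(C)[C@@H]1CC(=O)OC | intermediate
20 | 3α,19-bis(tert-butyldimethylsilyloxy)-13,14,15,16-tetranorlabd-8(17)-en-12-al | C=C1CC[C@@H]2[C@](C)(CO[Si](C)(C)C(C)(C)C)[C@H](O[Si](C)(C)C(C)(C)C)CC[C@@]2(C)[C@@H]1CC=O | intermediate
21 | dimethyl (S)-malate | COC(=O)C[C@H](O)C(=O)OC | starting material
22 | methyl (S)-3,4-dihydroxybutanoate | COC(=O)C[C@H](O)CO | intermediate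
23 | methyl (S)-4-(tert-butyldimethylsilyloxy)-3-hydroxybutanoate | COC(=O)C[C@H](O)CO[Si](C)(C)C(C)(C)C | intermediate
24 | methyl (12R,13R,14S)-3α,15,19-tris(tert-butyldimethylsilyloxy)-12,14-dihydroxylabd-8(17)-en-16-oate | C=C1CC[C@@H]2[C@](C)(CO[Si](C)(C)C(C)(C)C)[C@H](O[Si](C)(C)C(C)(C)C)CC[C@@]2(C)[C@@H]1C[C@@H](O)[C@@H](C(=O)OC)[C@H](O)CO[Si](C)(C)C(C)(C)C | intermediate
25 | methyl (12R,13R,14S)-3α,12,14,15,19-pentahydroxylabd-8(17)-en-16-oate | C=C1CC[C@@H]2[C@](C)(CO)[C@H](O)CC[C@@]2(C)[C@@H]1C[C@@H](O)[C@@H](C(=O)OC)[C@H](O)CO | intermediate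
26 | (12R,13R,14S)-3α,12,14,19-tetrahydroxy-5β,9βH,10α-labd-8(17)-en-16,15-olide, CNP0113086.1 | C=C1CC[C@@H]2[C@](C)(CO)[C@H](O)CC[C@@]2(C)[C@@H]1C[C@@H](O)[C@H]1C(=O)OC[C@H]1O | target

**Step count and risks**

Total step count: 18. Longest linear sequence: 15 steps (1 to 26 through steps 1–6, 8–14, 17 and 18).

Steps most likely to fail:

1. Step 8 (the step that goes beyond known chemistry). Closure of the tetrasubstituted C3=C4 bond may be slow, so that intermolecular enyne metathesis (oligomerisation) and hydrolysis of the mixed boronic ester take over. The fallback sets out from 8 and comes back at 15, using known reactions only and a different way of assembling ring A. Hydroxyl-directed epoxidation of the 2-substituted allylic alcohol (VO(acac)2, t-BuOOH) gives the epoxy alcohol F1. Silylation (TBSCl, imidazole) gives the epoxy silyl ether F2. Meinwald rearrangement (BF3·OEt2, −78 °C) gives the α-branched aldehyde F3, in which the former methylidene carbon has become C3. Vinylmagnesium bromide at −78 °C adds C2 to give the allylic alcohol F4. Ring-closing metathesis of the two monosubstituted vinyl groups with RuCl2(=CHPh)(H2IMes)(PCy3) gives the cyclohexenol F5, and MnO2 oxidation of the allylic alcohol gives 15.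

2. Step 10. The lithium dienolate may expel silanolate from C19 (β-elimination to the exocyclic methylidene ketone), and methylation may be incompletely face-selective. The fallback sets out from 14 and comes back at 16. The free hydroxy enone is converted with 2.2 equiv of LiN(iPr)2 into the alkoxide–enolate dianion, in which the oxygen on C19 cannot leave and lithium bridges O3 and O19. Methylation with MeI gives the methylated hydroxy enone F6, and silylation (TBSCl, imidazole) gives 16.

3. Step 17. The dianion aldol may show poor facial selectivity at the aldehyde carbon (C12), and the aldehyde may be enolised by the basic dianion. The fallback sets out from 23 (with 20) and comes back at 26, replacing substrate control by an Evans syn aldol. Silylation of 23 (TBSOTf, 2,6-lutidine) gives the bis-silyl ether ester F7, and saponification (LiOH, THF–H2O) gives the acid F8. Acylation of lithiated (S)-4-benzyl-1,3-oxazolidin-2-one through the mixed pivalic anhydride gives the imide F9. Its dibutylboron Z-enolate (Bu2BOTf, iPr2NEt, CH2Cl2, −78 °C) adds to aldehyde 20 to give the syn adduct F10, with C12 and C13 set by the auxiliary. HF·pyridine then removes the silyl groups, and the C15 hydroxyl displaces the auxiliary on lactonisation to give 26.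

**Further compounds**

F1 | step 8 | methyl 2-{3-[2-(hydroxymethyl)oxiran-2-yl]-2-methyl-6-methylidene-2-vinylcyclohexyl}acetate, epoxide epimers | C=C1CC[C@H](C2(CO)CO2)[C@@](C)(C=C)[C@@H]1CC(=O)OC
F2 | step 8 | tert-butyldimethylsilyl ether of F1 | C=C1CC[C@H](C2(CO[Si](C)(C)C(C)(C)C)CO2)[C@@](C)(C=C)[C@@H]1CC(=O)OC
F3 | step 8 | methyl 2-{3-[1-(tert-butyldimethylsilyloxy)-3-oxopropan-2-yl]-2-methyl-6-methylidene-2-vinylcyclohexyl}acetate, C4 epimers | C=C1CC[C@H](C(C=O)CO[Si](C)(C)C(C)(C)C)[C@@](C)(C=C)[C@@H]1CC(=O)OC
F4 | step 8 | methyl 2-{3-[1-(tert-butyldimethylsilyloxy)-3-hydroxypent-4-en-2-yl]-2-methyl-6-methylidene-2-vinylcyclohexyl}acetate, C3 and C4 epimers | C=C1CC[C@H](C(CO[Si](C)(C)C(C)(C)C)C(O)C=C)[C@@](C)(C=C)[C@@H]1CC(=O)OC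
F5 | step 8 | methyl 19-(tert-butyldimethylsilyloxy)-3-hydroxy-13,14,15,16,18-pentanorlabda-1,8(17)-dien-12-oate, C3 and C4 epimers | C=C1CC[C@@H]2C(CO[Si](C)(C)C(C)(C)C)C(O)C=C[C@@]2(C)[C@@H]1CC(=O)OC
F6 | step 10 | methyl 19-hydroxy-3-oxo-13,14,15,16-tetranorlabda-1,8(17)-dien-12-oate, C18 methyl equatorial | C=C1CC[C@@H]2[C@](C)(CO)C(=O)C=C[C@@]2(C)[C@@H]1CC(=O)OC
F7 | step 17 | methyl (S)-3,4-bis(tert-butyldimethylsilyloxy)butanoate | COC(=O)C[C@H](O[Si](C)(C)C(C)(C)C)CO[Si](C)(C)C(C)(C)C
F8 | step 17 | (S)-3,4-bis(tert-butyldimethylsilyloxy)butanoic acid | OC(=O)C[C@H](O[Si](C)(C)C(C)(C)C)CO[Si](C)(C)C(C)(C)C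
F9 | step 17 | (S)-4-benzyl-3-[(S)-3,4-bis(tert-butyldimethylsilyloxy)butanoyl]-1,3-oxazolidin-2-one | O=C(C[C@H](O[Si](C)(C)C(C)(C)C)CO[Si](C)(C)C(C)(C)C)N1C(=O)OC[C@@H]1Cc1ccccc1
F10 | step 17 | Evans syn aldol adduct of F9 and 20: N-acyl oxazolidinone at C16 with free 12-hydroxyl and silyl ethers at O3, O14, O15 and O19 | C=C1CC[C@@H]2[C@](C)(CO[Si](C)(C)C(C)(C)C)[C@H](O[Si](C)(C)C(C)(C)C)CC[C@@]2(C)[C@@H]1C[C@@H](O)[C@@H](C(=O)N1C(=O)OC[C@@H]1Cc1ccccc1)[C@H](O[Si](C)(C)C(C)(C)C)CO[Si](C)(C)C(C)(C)C
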